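**Plan**

- Locants: flavanone rings A and C are unprimed; the dimethylchromanone rings B (arene) and D (pyranone) are primed. Retrosynthesis: the three phenols become benzyl ethers, the C2–C6' bond is cut to 5,7-bis(benzyloxy)chromone and a C6' boronic acid, and the C4' ketone is traced back to a C3'=C4' alkene.
- Enabling feature: ring D is O1'–C2'–C3'–C4'–C4a'–C8a', with the C3' methylene next to C4'. O1' and C4a' are ortho neighbours on ring B, so a 1,1-dimethylallyl ether on O1' and a vinyl group on C4a' form a 1,7-diene whose two inner alkene carbons become C3' and C4'.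
- The diene is cut at O1'–C2' (allylic etherification) and at the C4a' vinyl group (methylenation of a salicylaldehyde). The chromone is cut at O1–C2 and C2–C3 to a phloroacetophenone dibenzyl ether and a one-carbon unit.
- Forward: ring B is bought as 2,3-dihydroxybenzaldehyde; ring D is closed by metathesis and oxygenated at C4'; the bromide becomes a boronic acid. Ring A is bought and ring C is built as a chromone; the halves are joined at C2–C6' and debenzylated.
- Stereochemistry: the only stereocentre, C2 (S), is set by a ligand-controlled rhodium-catalysed 1,4-addition (aryl to the Re face of C2). The final step is neutral, so it is kept.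

Key step: step 5

Assumption: (S)-configured atropisomeric diphosphine–rhodium catalysts are taken to show the same facial preference on chromones as on cyclic enones and coumarins (Re face of C2, giving 2S); if a trial on 18 shows the opposite sense, the (R)-ligand is used with no other change.

**Route**

Step 1
Reactants: 1 2,3-dihydroxybenzaldehyde
Product: 2 3-(benzyloxy)-2-hydroxybenzaldehyde
Conditions: NaH (2.2 equiv), DMSO, rt; BnBr (1.0 equiv), rt; aq HCl work-up
Reagents that add atoms: benzyl bromide, BrCc1ccccc1
Why: Williamson etherification of the dianion, in which the 2-oxide is delocalised into the formyl group, so the 3-oxide is the more nucleophilic site and takes the single equivalent of benzyl bromide.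

Step 2
Reactants: 2 3-(benzyloxy)-2-hydroxybenzaldehyde
Product: 3 3-(benzyloxy)-5-bromo-2-hydroxybenzaldehyde
Conditions: Br2 (1.05 equiv), NaOAc, AcOH, rt
Reagents that add atoms: bromine, BrBr
Why: Electrophilic aromatic bromination goes para to the free hydroxyl and meta to the formyl group (C5), as for o-vanillin, and the acetate buffer keeps the benzyl ether safe from HBr.

Step 3
Reactants: 3 3-(benzyloxy)-5-bromo-2-hydroxybenzaldehyde; 4 tert-butyl 2-methylbut-3-en-2-yl carbonate
Product: 5 3-(benzyloxy)-5-bromo-2-[(2-methylbut-3-en-2-yl)oxy]benzaldehyde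
Conditions: Pd(PPh3)4 (5 mol%), 4 (1.5 equiv), THF, 4 Å MS, 0 °C
Reagents that add atoms: none
Why: Tsuji–Trost O-allylation (reverse prenylation) in which zerovalent palladium ionises the tertiary carbonate with loss of CO2, the tert-butoxide formed deprotonates the phenol, and the phenoxide attacks the 1,1-dimethylallyl palladium cation at its more substituted terminus under kinetic control at 0 °C.

Step 4
Reactants: 5 3-(benzyloxy)-5-bromo-2-[(2-methylbut-3-en-2-yl)oxy]benzaldehyde; 6 methyltriphenylphosphonium bromide
Product: 8 1-(benzyloxy)-5-bromo-3-ethenyl-2-[(2-methylbut-3-en-2-yl)oxy]benzene, via methylenetriphenylphosphorane 7 (not isolated)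
Conditions: 6 (1.3 equiv), KOtBu (1.25 equiv), THF, 0 °C; then 5, 0 °C to rt
Reagents that add atoms: none
Why: Wittig methylenation of a non-enolisable aryl aldehyde by the preformed unstabilised ylide, to which the aryl bromide and both ethers are inert at or below room temperature.

Step 5
Reactants: 8 1-(benzyloxy)-5-bromo-3-ethenyl-2-[(2-methylbut-3-en-2-yl)oxy]benzene
Product: 9 8-(benzyloxy)-6-bromo-2,2-dimethyl-2H-chromene
Conditions: second-generation Grubbs catalyst RuCl2(=CHPh)(PCy3)(H2IMes) (5 mol%), CH2Cl2 (0.01 M), 40 °C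
Reagents that add atoms: none
Why: The ruthenium benzylidene exchanges with the unhindered styrene terminus, and the resulting aryl-substituted alkylidene undergoes [2+2] cycloaddition with the neighbouring vinyl group of the 1,1-dimethylallyl ether; cycloreversion of the ruthenacyclobutane forms C3'=C4' and releases ethylene. The closest known reaction type is the ring-closing metathesis of ortho-vinylaryl allyl ethers to 2H-chromenes. Ring D is closed as a six-membered ring by ring-closing olefin metathesis of a 1,7-diene held on ring B, the new double bond lying inside the ring. No stereocentre is formed. The step needs ring closure to win over intermolecular styrene metathesis and over loss or shift of the tertiary allyl group; the ortho arrangement on ring B, the geminal methyl groups at C2' (Thorpe–Ingold effect and a neopentylic vinyl group that does not homodimerise), high dilution and 40 °C should secure this. Both ortho positions and the para position of the aryl ether are substituted, so no aromatic Claisen product can form.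

Step 6
Reactants: 9 8-(benzyloxy)-6-bromo-2,2-dimethyl-2H-chromene
Product: 10 rac-8-(benzyloxy)-6-bromo-2,2-dimethyl-3,4-dihydro-2H-chromen-4-ol
Conditions: Co(acac)2 (20 mol%), PhSiH3 (2 equiv), O2 (1 atm), THF, rt
Reagents that add atoms: dioxygen, O=O
Why: Mukaiyama hydration, in which hydrogen-atom transfer from a cobalt hydride to C3' gives the benzylic C4' radical that is trapped by O2 and reduced to the alcohol, so oxygen arrives at C4'; the carbinol centre is racemic and is erased in step 7.

Step 7
Reactants: 10 rac-8-(benzyloxy)-6-bromo-2,2-dimethyl-3,4-dihydro-2H-chromen-4-ol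
Product: 11 8-(benzyloxy)-6-bromo-2,2-dimethyl-2,3-dihydro-4H-chromen-4-one
Conditions: Dess–Martin periodinane (1.3 equiv), CH2Cl2, rt
Reagents that add atoms: none
Why: Dess–Martin oxidation of a secondary benzylic alcohol under near-neutral conditions, which leaves the aryl bromide, the benzyl ether and the tertiary alkyl aryl ether untouched.

Step 8
Reactants: 11 8-(benzyloxy)-6-bromo-2,2-dimethyl-2,3-dihydro-4H-chromen-4-one
Product: 12 8-(benzyloxy)-2,2-dimethyl-6-(4,4,5,5-tetramethyl-1,3,2-dioxaborolan-2-yl)-2,3-dihydro-4H-chromen-4-one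
Conditions: B2pin2 (1.2 equiv), Pd(dppf)Cl2 (3 mol%), KOAc (3 equiv), 1,4-dioxane, 90 °C
Reagents that add atoms: bis(pinacolato)diboron, CC1(C)OB(OC1(C)C)B1OC(C)(C)C(C)(C)O1
Why: Miyaura borylation of an aryl bromide, with acetate too weak a base to cause Suzuki homocoupling or enolate chemistry of the chromanone.

Step 9
Reactants: 12 8-(benzyloxy)-2,2-dimethyl-6-(4,4,5,5-tetramethyl-1,3,2-dioxaborolan-2-yl)-2,3-dihydro-4H-chromen-4-one
Product: 13 [8-(benzyloxy)-2,2-dimethyl-4-oxo-3,4-dihydro-2H-chromen-6-yl]boronic acid
Conditions: NaIO4 (3 equiv), NH4OAc (3 equiv), acetone/H2O (1:1), rt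
Reagents that add atoms: water, O
Why: Oxidative deprotection of a pinacol boronate, in which periodate cleaves the pinacol released by the hydrolysis equilibrium and so drives the ester to the free boronic acid without touching ketone or ethers.

Step 10
Reactants: 14 2,4,6-trihydroxyacetophenone
Product: 15 1-[2,4-bis(benzyloxy)-6-hydroxyphenyl]ethan-1-one
Conditions: BnBr (2.1 equiv), K2CO3 (2.2 equiv), DMF, rt
Reagents that add atoms: benzyl bromide, BrCc1ccccc1
Why: Williamson etherification that stops at the dibenzyl ether because the remaining ortho hydroxyl is locked in a hydrogen bond to the acetyl carbonyl and is the least nucleophilic.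

Step 11
Reactants: 15 1-[2,4-bis(benzyloxy)-6-hydroxyphenyl]ethan-1-one; 16 N,N-dimethylformamide dimethyl acetal
Product: 18 5,7-bis(benzyloxy)-4H-chromen-4-one, via dimethylamino enone 17 (not isolated)
Conditions: 16 (3 equiv), toluene, 95 °C; then conc. HCl, CH2Cl2, 40 °C
Reagents that add atoms: none
Why: Enaminone formation from the methyl ketone and the amide acetal, then acid-promoted 6-endo-trig oxa-Michael addition of the phenol and loss of dimethylamine, closes ring C as the chromone.

Step 12
Reactants: 18 5,7-bis(benzyloxy)-4H-chromen-4-one; 13 [8-(benzyloxy)-2,2-dimethyl-4-oxo-3,4-dihydro-2H-chromen-6-yl]boronic acid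
Product: 19 (2S)-5,7-bis(benzyloxy)-2-[8-(benzyloxy)-2,2-dimethyl-4-oxo-3,4-dihydro-2H-chromen-6-yl]-2,3-dihydro-4H-chromen-4-one
Conditions: [Rh(OH)(cod)]2 (2.5 mol%), (S)-MeO-F12-BIPHEP [(S)-2,2'-bis[bis(3,4,5-trifluorophenyl)phosphino]-6,6'-dimethoxy-1,1'-biphenyl] (5.5 mol%), 13 (2.5 equiv), toluene/H2O (10:1), 25–40 °C
Reagents that add atoms: none
Why: Hayashi–Miyaura asymmetric 1,4-addition, in which the aryl group passes from boron to monovalent rhodium, C2=C3 inserts and the rhodium enolate is protonated by water, while the electron-poor diphosphine shields one face of the chromone so that the aryl group reaches the Re face of C2 and sets it as S under base-free conditions that should not open the flavanone.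

Step 13
Reactants: 19 (2S)-5,7-bis(benzyloxy)-2-[8-(benzyloxy)-2,2-dimethyl-4-oxo-3,4-dihydro-2H-chromen-6-yl]-2,3-dihydro-4H-chromen-4-one
Product: 20 (2S)-5,7-dihydroxy-2-(8-hydroxy-2,2-dimethyl-4-oxo-3,4-dihydro-2H-chromen-6-yl)-2,3-dihydro-4H-chromen-4-one
Conditions: H2 (1 atm), Pd/C (10 wt%), EtOAc/MeOH, rt
Reagents that add atoms: none
Why: Hydrogenolysis of the three benzyl aryl ethers under neutral conditions, where C2 (which epimerises only through acid- or base-induced opening to the chalcone) is kept and the two electron-rich aryl ketones should not be reduced at 1 atm.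

**Compound list**

1 | 2,3-dihydroxybenzaldehyde | O=Cc1cccc(O)c1O | starting material
2 | 3-(benzyloxy)-2-hydroxybenzaldehyde | O=Cc1cccc(OCc2ccccc2)c1O | intermediate
3 | 3-(benzyloxy)-5-bromo-2-hydroxybenzaldehyde | O=Cc1cc(Br)cc(OCc2ccccc2)c1O | intermediate
4 | tert-butyl 2-methylbut-3-en-2-yl carbonate | C=CC(C)(C)OC(=O)OC(C)(C)C | starting material
5 | 3-(benzyloxy)-5-bromo-2-[(2-methylbut-3-en-2-yl)oxy]benzaldehyde | C=CC(C)(C)Oc1c(C=O)cc(Br)cc1OCc1ccccc1 | intermediate
6 | methyltriphenylphosphonium bromide | C[P+](c1ccccc1)(c1ccccc1)c1ccccc1.[Br-] | starting material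
7 | methylenetriphenylphosphorane | C=P(c1ccccc1)(c1ccccc1)c1ccccc1 | intermediate
8 | 1-(benzyloxy)-5-bromo-3-ethenyl-2-[(2-methylbut-3-en-2-yl)oxy]benzene | C=CC(C)(C)Oc1c(C=C)cc(Br)cc1OCc1ccccc1 | intermediate
9 | 8-(benzyloxy)-6-bromo-2,2-dimethyl-2H-chromene | CC1(C)C=Cc2cc(Br)cc(OCc3ccccc3)c2O1 | intermediate
10 | rac-8-(benzyloxy)-6-bromo-2,2-dimethyl-3,4-dihydro-2H-chromen-4-ol | CC1(C)CC(O)c2cc(Br)cc(OCc3ccccc3)c2O1 | intermediate
11 | 8-(benzyloxy)-6-bromo-2,2-dimethyl-2,3-dihydro-4H-chromen-4-one | CC1(C)CC(=O)c2cc(Br)cc(OCc3ccccc3)c2O1 | intermediate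
12 | 8-(benzyloxy)-2,2-dimethyl-6-(4,4,5,5-tetramethyl-1,3,2-dioxaborolan-2-yl)-2,3-dihydro-4H-chromen-4-one | CC1(C)CC(=O)c2cc(B3OC(C)(C)C(C)(C)O3)cc(OCc3ccccc3)c2O1 | intermediate
13 | [8-(benzyloxy)-2,2-dimethyl-4-oxo-3,4-dihydro-2H-chromen-6-yl]boronic acid | CC1(C)CC(=O)c2cc(B(O)O)cc(OCc3ccccc3)c2O1 | intermediate
14 | 2,4,6-trihydroxyacetophenone | CC(=O)c1c(O)cc(O)cc1O | starting material
15 | 1-[2,4-bis(benzyloxy)-6-hydroxyphenyl]ethan-1-one | CC(=O)c1c(O)cc(OCc2ccccc2)cc1OCc1ccccc1 | intermediate
16 | N,N-dimethylformamide dimethyl acetal | COC(OC)N(C)C | starting material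
17 | (E)-1-[2,4-bis(benzyloxy)-6-hydroxyphenyl]-3-(dimethylamino)prop-2-en-1-one | CN(C)/C=C/C(=O)c1c(O)cc(OCc2ccccc2)cc1OCc1ccccc1 | intermediate
18 | 5,7-bis(benzyloxy)-4H-chromen-4-one | O=c1ccoc2cc(OCc3ccccc3)cc(OCc3ccccc3)c12 | intermediate
19 | (2S)-5,7-bis(benzyloxy)-2-[8-(benzyloxy)-2,2-dimethyl-4-oxo-3,4-dihydro-2H-chromen-6-yl]-2,3-dihydro-4H-chromen-4-one | CC1(C)CC(=O)c2cc([C@@H]3CC(=O)c4c(OCc5ccccc5)cc(OCc5ccccc5)cc4O3)cc(OCc3ccccc3)c2O1 | intermediate
20 | (2S)-5,7-dihydroxy-2-(8-hydroxy-2,2-dimethyl-4-oxo-3,4-dihydro-2H-chromen-6-yl)-2,3-dihydro-4H-chromen-4-one | CC1(C)CC(=O)c2cc([C@@H]3CC(=O)c4c(O)cc(O)cc4O3)cc(O)c2O1 | target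

**Step count**

Total step count: 13.
Longest linear sequence: 11 steps (steps 1–9, 12 and 13); the chromone branch (steps 10 and 11) joins at step 12.

**Steps most likely to fail**

Step 12. Insertion of the donor-substituted, peri-hindered chromone into the aryl–rhodium bond may be slow enough for protodeboronation to consume the boronic acid. Facial discrimination may also suffer from the 5-benzyloxy group, and reversible ring opening to the chalcone could erode the enantiomeric purity. The fallback gives up catalyst control and sets out from 13 and 18. An achiral, base-free conjugate addition with a cationic divalent-palladium catalyst (Pd(OCOCF3)2, 2,2'-bipyridine, aqueous 1,2-dichloroethane, 60 °C) should give racemic 5,7-bis(benzyloxy)-2-[8-(benzyloxy)-2,2-dimethyl-4-oxo-3,4-dihydro-2H-chromen-6-yl]-2,3-dihydro-4H-chromen-4-one F4. Preparative chromatography on an amylose tris(3,5-dimethylphenylcarbamate) phase should separate it into 19 and (2R)-5,7-bis(benzyloxy)-2-[8-(benzyloxy)-2,2-dimethyl-4-oxo-3,4-dihydro-2H-chromen-6-yl]-2,3-dihydro-4H-chromen-4-one F5. F5 is racemised through the ring-opened chalcone (DBU cat., THF) and separated again; the route is rejoined at 19.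

Step 3. The kinetically formed tertiary ether may be re-ionised by zerovalent palladium, since the salicylaldehyde phenoxide is a good leaving group, and drift to the linear prenyl ether. Attack by the doubly ortho-substituted, hydrogen-bonded phenoxide may also be too slow. The fallback sets out from 3 and builds the ether by copper catalysis instead. 3-Chloro-3-methylbut-1-yne, CuCl2·2H2O (cat.) and DBU in MeCN at 0 °C should give 3-(benzyloxy)-5-bromo-2-[(2-methylbut-3-yn-2-yl)oxy]benzaldehyde F1. Semihydrogenation (H2, Pd/CaCO3 poisoned with Pb(OAc)2, quinoline, EtOAc) then reduces the alkyne to the alkene, and the route is rejoined at 5.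

Step 6. The radical hydration may stop short, or leak into simple reduction of the alkene to the chroman or into peroxide by-products. The fallback sets out from 9 and brings in the C4' oxygen by an ionic path. NBS in aqueous DMSO at 0 °C should open the bromonium ion with water at the benzylic carbon and give trans-8-(benzyloxy)-3,6-dibromo-2,2-dimethyl-3,4-dihydro-2H-chromen-4-ol F2. Dess–Martin oxidation gives rac-8-(benzyloxy)-3,6-dibromo-2,2-dimethyl-2,3-dihydro-4H-chromen-4-one F3. Zn dust in AcOH at rt removes the bromine alpha to the ketone and leaves the aryl bromide; the route is rejoined at 11.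

**Further compounds**

F1 | step 3 | 3-(benzyloxy)-5-bromo-2-[(2-methylbut-3-yn-2-yl)oxy]benzaldehyde | C#CC(C)(C)Oc1c(C=O)cc(Br)cc1OCc1ccccc1
F2 | step 6 | trans-8-(benzyloxy)-3,6-dibromo-2,2-dimethyl-3,4-dihydro-2H-chromen-4-ol (racemic, one enantiomer drawn) | CC1(C)Oc2c(OCc3ccccc3)cc(Br)cc2[C@H](O)[C@H]1Br
F3 | step 6 | rac-8-(benzyloxy)-3,6-dibromo-2,2-dimethyl-2,3-dihydro-4H-chromen-4-one | CC1(C)Oc2c(OCc3ccccc3)cc(Br)cc2C(=O)C1Br
F4 | step 12 | rac-5,7-bis(benzyloxy)-2-[8-(benzyloxy)-2,2-dimethyl-4-oxo-3,4-dihydro-2H-chromen-6-yl]-2,3-dihydro-4H-chromen-4-one | CC1(C)CC(=O)c2cc(C3CC(=O)c4c(OCc5ccccc5)cc(OCc5ccccc5)cc4O3)cc(OCc3ccccc3)c2O1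
F5 | step 12 | (2R)-5,7-bis(benzyloxy)-2-[8-(benzyloxy)-2,2-dimethyl-4-oxo-3,4-dihydro-2H-chromen-6-yl]-2,3-dihydro-4H-chromen-4-one | CC1(C)CC(=O)c2cc([C@H]3CC(=O)c4c(OCc5ccccc5)cc(OCc5ccccc5)cc4O3)cc(OCc3ccccc3)c2O1
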